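**Plan**

- Retrosynthesis (ring A = the hexasubstituted benzene ring; side-chain carbons numbered C1' at the benzylic CH2 to C24'): the two phenol O–H groups go back to ubiquinone-6 and then to two O–CH3 groups of a tetramethyl ether; the chain is cut at C13'–C14', then C13' is cut from C12', then ring A is cut from C1'.
- Forward: ring A (2,3,4,5-tetramethoxytoluene) is farnesylated (C1'–C12'); the terminal (E)-methyl C12' is oxidised and extended by one carbon to a C13' iodide; the C14'–C24' part arrives as a terminal alkyne made from geranylacetone; the chain is closed at C13'–C14'; ring A is then oxidised to the quinone and reduced to the hydroquinone.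
- Enabling feature: C14'(H)=C15'(CH3) is a trisubstituted double bond whose methyl is cis to C13'. This is the pattern left by syn addition of CH3–metal across a terminal C14'≡C15' triple bond followed by retentive C–C bond formation at C14'. C13' is a primary sp3 carbon, separated from C10'=C11' by C12', so it can serve as an unhindered alkyl iodide.
- Stereochemistry: C2'=C3' and C6'=C7' come from (2E,6E)-farnesyl bromide and C18'=C19' from (E)-geranylacetone; C10'=C11' becomes stereogenic, and E, in the allylic oxidation; C14'=C15' is created E in the key step. The target has no stereocentre.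
- Helpers and their removal: the alkyne oxidation level at C14'–C15' and the iodide on C13' are consumed in the key step; the PhS group on C13' is exchanged for iodide; of the four O-methyl groups on ring A, two are lost in the cerium oxidation and two belong to the target.

Key step: step 7

Remark: 2,3,4,5-tetramethoxytoluene, (2E,6E)-farnesyl bromide and (E)-geranylacetone are taken as purchasable single isomers; the target is air-sensitive, so step 9 and its work-up are run under argon with degassed solvents.

**Route**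

Step 1
Reactants: 1 2,3,4,5-tetramethoxytoluene; 2 (2E,6E)-farnesyl bromide
Product: 5 1,2,3,4-tetramethoxy-5-methyl-6-[(2E,6E)-3,7,11-trimethyldodeca-2,6,10-trien-1-yl]benzene, via aryllithium 3 (not isolated), via arylcopper 4 (not isolated)
Conditions: n-BuLi, TMEDA, Et2O/hexane, 0 °C → rt; CuBr·SMe2, THF, −40 °C; then 2, −40 °C → rt
Reagents that add atoms: none
Why: Directed ortho-lithiation at the only C–H of ring A (next to a methoxy group), transmetalation to copper and SN2 (α-selective) allylation of the arylcopper by the primary allylic bromide should join ring A to C1' without touching the 2E,6E geometry.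

Step 2
Reactants: 5 1,2,3,4-tetramethoxy-5-methyl-6-[(2E,6E)-3,7,11-trimethyldodeca-2,6,10-trien-1-yl]benzene
Product: 6 (2E,6E,10E)-2,6,10-trimethyl-12-(2,3,4,5-tetramethoxy-6-methylphenyl)dodeca-2,6,10-trien-1-ol
Conditions: SeO2 (cat.), t-BuOOH, salicylic acid (cat.), CH2Cl2, 0 °C → rt, stopped at partial conversion with recovery of 5
Reagents that add atoms: tert-butyl hydroperoxide, CC(C)(C)OO; selenium dioxide, O=[Se]=O
Why: Riley allylic oxidation (ene reaction, then [2,3]-sigmatropic shift) is expected to favour the least hindered, terminal isopropylidene unit of a polyprenyl chain and to oxidise the methyl trans to the chain, which makes C10'=C11' stereogenic with E geometry and functionalises C12'.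

Step 3
Reactants: 6 (2E,6E,10E)-2,6,10-trimethyl-12-(2,3,4,5-tetramethoxy-6-methylphenyl)dodeca-2,6,10-trien-1-ol
Product: 7 1-[(2E,6E,10E)-12-bromo-3,7,11-trimethyldodeca-2,6,10-trien-1-yl]-2,3,4,5-tetramethoxy-6-methylbenzene
Conditions: CBr4, PPh3, CH2Cl2, 0 °C
Reagents that add atoms: carbon tetrabromide, BrC(Br)(Br)Br
Why: The Appel reaction displaces the oxyphosphonium group by bromide at the primary allylic carbon under neutral conditions, so neither the olefin geometry nor the acid-sensitive electron-rich arene and polyene should be disturbed.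

Step 4
Reactants: 7 1-[(2E,6E,10E)-12-bromo-3,7,11-trimethyldodeca-2,6,10-trien-1-yl]-2,3,4,5-tetramethoxy-6-methylbenzene
Product: 8 1,2,3,4-tetramethoxy-5-methyl-6-[(2E,6E,10E)-3,7,11-trimethyl-13-(phenylsulfanyl)trideca-2,6,10-trien-1-yl]benzene
Conditions: PhSMe, n-BuLi, DABCO, THF, 0 °C; then 7, −78 → 0 °C
Reagents that add atoms: thioanisole, CSc1ccccc1
Why: SN2 alkylation of (phenylsulfanyl)methyllithium by the primary allylic bromide is the classical one-carbon homologation of allylic halides and should install C13' with a sulfur handle.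

Step 5
Reactants: 8 1,2,3,4-tetramethoxy-5-methyl-6-[(2E,6E,10E)-3,7,11-trimethyl-13-(phenylsulfanyl)trideca-2,6,10-trien-1-yl]benzene
Product: 10 1-[(2E,6E,10E)-13-iodo-3,7,11-trimethyltrideca-2,6,10-trien-1-yl]-2,3,4,5-tetramethoxy-6-methylbenzene, via sulfonium iodide 9 (not isolated)
Conditions: MeI (excess), NaI, DMF, 70 °C, dark
Reagents that add atoms: methyl iodide, CI; sodium iodide, [Na+].[I-]
Why: S-methylation gives a methyl(phenyl)sulfonium salt whose primary CH2 is attacked by iodide (SN2 dealkylation of a sulfonium salt), which should turn C13'–SPh into C13'–I with loss of thioanisole.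

Step 6
Reactants: 11 (5E)-6,10-dimethylundeca-5,9-dien-2-one ((E)-geranylacetone)
Product: 15 (5E)-6,10-dimethylundeca-5,9-dien-1-yne, via lithium enolate 12 (not isolated), via enol phosphate 13 (not isolated), via lithium acetylide 14 (not isolated)
Conditions: LiN(i-Pr)2 (1.05 equiv), THF, −78 °C; ClP(O)(OEt)2, −78 °C → rt; then LiN(i-Pr)2 (2.3 equiv), −78 °C → rt; H2O
Reagents that add atoms: none
Why: Kinetic deprotonation at the methyl group, O-phosphorylation and base-induced elimination of the enol phosphate (methyl ketone to terminal alkyne conversion) should deliver the C14'–C24' alkyne without touching the (E) C18'=C19' bond.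

Step 7
Reactants: 15 (5E)-6,10-dimethylundeca-5,9-dien-1-yne; 10 1-[(2E,6E,10E)-13-iodo-3,7,11-trimethyltrideca-2,6,10-trien-1-yl]-2,3,4,5-tetramethoxy-6-methylbenzene
Product: 18 1-[(2E,6E,10E,14E,18E)-3,7,11,15,19,23-hexamethyltetracosa-2,6,10,14,18,22-hexaen-1-yl]-2,3,4,5-tetramethoxy-6-methylbenzene, via alkenylalane 16 (not isolated), via alkenylzinc bromide 17 (not isolated)
Conditions: 15 (1.5 equiv), AlMe3 (2 equiv per alkyne), Cp2ZrCl2 (0.2 equiv), CH2Cl2, 0 °C → rt; volatiles removed in vacuo; ZnBr2, THF, 0 °C; then 10, Pd2(dba)3 (cat.), PCyp3 (cat.), N-methylimidazole, THF/NMP, 60–80 °C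
Reagents that add atoms: trimethylaluminium, C[Al](C)C
Why: Proposed new method: the closest known reaction types are the zirconocene-catalysed methylalumination of terminal alkynes telescoped with Pd- or Ni-catalysed coupling of the alkenylalane to sp2 or benzylic halides, and the Pd/PCyp3 Negishi coupling of preformed alkenylzinc halides with unactivated primary alkyl iodides; what has not been shown is their union, a carboalumination-derived alkenyl metal coupled in the same flask with a β-hydrogen-bearing homoallylic iodide. Mechanistically, CH3–Zr adds syn across C14'≡C15' of 15 with methyl going to the internal carbon, zirconium-to-aluminium exchange gives the (E)-alkenylalane 16, ZnBr2 takes over the alkenyl ligand to give 17, electron-rich zerovalent palladium inserts into the C13'–I bond of 10 by an SN2-type oxidative addition, and transmetalation followed by reductive elimination forms C13'–C14' with retention at the sp2 carbon. No ring is closed and no stereocentre is made; the one new stereo-element, the E geometry of C14'=C15', follows from the syn addition, which places the new methyl cis to the metal and therefore cis to C13'. The step needs regioselectivity (methyl to C15', expected from the steric and electronic bias of a terminal alkyne), alkenyl-over-methyl transfer (favoured by stripping excess AlMe3 before ZnBr2 is added and by the faster exchange of sp2 ligands), and coupling in preference to β-hydride loss towards a C10'–C13' diene (favoured by the bulky, strongly donating PCyp3 ligand and the N-methylimidazole-activated zinc reagent). The isolated trisubstituted olefins and the four aryl methyl ethers should be inert to AlMe3/Cp2ZrCl2, which carbometalates only the terminal alkyne, and C13' has no five- or six-membered cyclisation mode onto an olefin.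

Step 8
Reactants: 18 1-[(2E,6E,10E,14E,18E)-3,7,11,15,19,23-hexamethyltetracosa-2,6,10,14,18,22-hexaen-1-yl]-2,3,4,5-tetramethoxy-6-methylbenzene
Product: 19 ubiquinone-6 (2-[(2E,6E,10E,14E,18E)-3,7,11,15,19,23-hexamethyltetracosa-2,6,10,14,18,22-hexaen-1-yl]-5,6-dimethoxy-3-methylcyclohexa-2,5-diene-1,4-dione)
Conditions: (NH4)2Ce(NO3)6 (2.5 equiv), pyridine-2,6-dicarboxylic acid, MeCN/CH2Cl2/H2O, 0 °C
Reagents that add atoms: water, O
Why: Oxidative demethylation by tetravalent cerium (single-electron oxidation of ring A, water addition ipso to methoxy groups, loss of methanol) should give the para-quinone, because the methoxy groups next to the methyl and next to the chain are the only para-related oxygen pair on ring A, and the isolated olefins are not expected to be oxidised at 0 °C.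

Step 9
Reactants: 19 ubiquinone-6
Product: 20 ubiquinol-6 (2-[(2E,6E,10E,14E,18E)-3,7,11,15,19,23-hexamethyltetracosa-2,6,10,14,18,22-hexaen-1-yl]-5,6-dimethoxy-3-methylbenzene-1,4-diol)
Conditions: Na2S2O4, Et2O/H2O, rt, argon, degassed solvents
Reagents that add atoms: none
Why: Dithionite reduction of the para-quinone to the hydroquinone is a neutral two-electron, two-proton process that should avoid acid-catalysed chromanol cyclisation of a phenol onto C2'=C3' and, with air excluded, re-oxidation.

**Compound list**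

1 | 2,3,4,5-tetramethoxytoluene | Cc1cc(OC)c(OC)c(OC)c1OC | starting material
2 | (2E,6E)-farnesyl bromide | BrC/C=C(\C)CC/C=C(\C)CCC=C(C)C | starting material
3 | (2,3,4,5-tetramethoxy-6-methylphenyl)lithium, not isolated | [Li]c1c(C)c(OC)c(OC)c(OC)c1OC | intermediate
4 | (2,3,4,5-tetramethoxy-6-methylphenyl)copper, not isolated | [Cu]c1c(C)c(OC)c(OC)c(OC)c1OC | intermediate
5 | 1,2,3,4-tetramethoxy-5-methyl-6-[(2E,6E)-3,7,11-trimethyldodeca-2,6,10-trien-1-yl]benzene | COc1c(OC)c(C)c(C/C=C(\C)CC/C=C(\C)CCC=C(C)C)c(OC)c1OC | intermediate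
6 | (2E,6E,10E)-2,6,10-trimethyl-12-(2,3,4,5-tetramethoxy-6-methylphenyl)dodeca-2,6,10-trien-1-ol | COc1c(OC)c(C)c(C/C=C(\C)CC/C=C(\C)CC/C=C(\C)CO)c(OC)c1OC | intermediate
7 | 1-[(2E,6E,10E)-12-bromo-3,7,11-trimethyldodeca-2,6,10-trien-1-yl]-2,3,4,5-tetramethoxy-6-methylbenzene | COc1c(OC)c(C)c(C/C=C(\C)CC/C=C(\C)CC/C=C(\C)CBr)c(OC)c1OC | intermediate
8 | 1,2,3,4-tetramethoxy-5-methyl-6-[(2E,6E,10E)-3,7,11-trimethyl-13-(phenylsulfanyl)trideca-2,6,10-trien-1-yl]benzene | COc1c(OC)c(C)c(C/C=C(\C)CC/C=C(\C)CC/C=C(\C)CCSc2ccccc2)c(OC)c1OC | intermediate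
9 | methyl(phenyl)[(3E,7E,11E)-3,7,11-trimethyl-13-(2,3,4,5-tetramethoxy-6-methylphenyl)trideca-3,7,11-trien-1-yl]sulfonium iodide, racemic at sulfur, not isolated | COc1c(OC)c(C)c(C/C=C(\C)CC/C=C(\C)CC/C=C(\C)CC[S+](C)c2ccccc2)c(OC)c1OC.[I-] | intermediate
10 | 1-[(2E,6E,10E)-13-iodo-3,7,11-trimethyltrideca-2,6,10-trien-1-yl]-2,3,4,5-tetramethoxy-6-methylbenzene | COc1c(OC)c(C)c(C/C=C(\C)CC/C=C(\C)CC/C=C(\C)CCI)c(OC)c1OC | intermediate
11 | (5E)-6,10-dimethylundeca-5,9-dien-2-one ((E)-geranylacetone) | CC(=O)CC/C=C(\C)CCC=C(C)C | starting material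
12 | lithium (5E)-6,10-dimethylundeca-1,5,9-trien-2-olate, not isolated | [Li]OC(=C)CC/C=C(\C)CCC=C(C)C | intermediate
13 | diethyl (5E)-6,10-dimethylundeca-1,5,9-trien-2-yl phosphate, not isolated | C=C(OP(=O)(OCC)OCC)CC/C=C(\C)CCC=C(C)C | intermediate
14 | [(5E)-6,10-dimethylundeca-5,9-dien-1-yn-1-yl]lithium, not isolated | [Li]C#CCC/C=C(\C)CCC=C(C)C | intermediate
15 | (5E)-6,10-dimethylundeca-5,9-dien-1-yne | C#CCC/C=C(\C)CCC=C(C)C | intermediate
16 | dimethyl[(1E,5E)-2,6,10-trimethylundeca-1,5,9-trien-1-yl]alane, not isolated | C[Al](C)/C=C(\C)CC/C=C(\C)CCC=C(C)C | intermediate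
17 | bromo[(1E,5E)-2,6,10-trimethylundeca-1,5,9-trien-1-yl]zinc, not isolated | Br[Zn]/C=C(\C)CC/C=C(\C)CCC=C(C)C | intermediate
18 | 1-[(2E,6E,10E,14E,18E)-3,7,11,15,19,23-hexamethyltetracosa-2,6,10,14,18,22-hexaen-1-yl]-2,3,4,5-tetramethoxy-6-methylbenzene | COc1c(OC)c(C)c(C/C=C(\C)CC/C=C(\C)CC/C=C(\C)CC/C=C(\C)CC/C=C(\C)CCC=C(C)C)c(OC)c1OC | intermediate
19 | ubiquinone-6 | COC1=C(OC)C(=O)C(C)=C(C/C=C(\C)CC/C=C(\C)CC/C=C(\C)CC/C=C(\C)CC/C=C(\C)CCC=C(C)C)C1=O | intermediate
20 | ubiquinol-6 | COc1c(O)c(C)c(C/C=C(\C)CC/C=C(\C)CC/C=C(\C)CC/C=C(\C)CC/C=C(\C)CCC=C(C)C)c(O)c1OC | target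

**Step count and risks**

Total step count: 9. Longest linear sequence: 8 (steps 1–5, then 7–9); step 6 is the one-step side branch.

Steps most likely to fail:

1. Step 7 (proposed new method). What may go wrong: transfer of a methyl ligand from aluminium or zinc to palladium in place of the alkenyl group; β-hydride elimination from the C13'–palladium intermediate before transmetalation; incomplete aluminium-to-zinc exchange. Fallback with known chemistry, setting out from 15 and 10 and coming back at 18: the alkenylalane 16 is made as before and cleaved with I2 (THF, −30 °C) to the alkenyl iodide (1E,5E)-1-iodo-2,6,10-trimethylundeca-1,5,9-triene F1. Separately, 10 is converted by iodine–lithium exchange (t-BuLi, 2 equiv, Et2O, −78 °C) into the homoallyllithium F2 and with ZnBr2 into the homoallylzinc bromide F3. Negishi coupling of F3 with F1 (Pd(PPh3)4 cat., THF, rt), the polarity-inverted and well-established alkenyl iodide/homoallylzinc pairing, should give 18 with retention of the E geometry.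

2. Step 2. What may go wrong: insufficient site discrimination between the three trisubstituted double bonds (ene reaction at an internal olefin or at the benzylic–allylic C1' position) and over-oxidation to the enal. Fallback, setting out from 5 and coming back at 6: terminal-selective bromohydrin formation (NBS, THF/H2O, 0 °C) should give the racemic bromohydrin F4, which is closed with K2CO3/MeOH to the racemic terminal epoxide F5. Cleavage with H5IO6 (THF/H2O) gives the C10' aldehyde F6. Wittig olefination with Ph3P=C(CH3)CO2Et (CH2Cl2, rt) builds C10'=C11' as the (E)-enoate F7, and reduction with i-Bu2AlH (CH2Cl2, −78 °C) gives 6.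

3. Step 4. What may go wrong: allylic transposition (SN2' attack), competing deprotonation of the doubly activated benzylic–allylic C1' methylene by the basic organolithium, and decomposition of the labile allylic bromide. Fallback, setting out from 6 and coming back at 10 (it replaces steps 3–5): oxidation with MnO2 (CH2Cl2, rt) gives the (E)-enal F8 and Wittig methylenation (Ph3PCH3Br, KOt-Bu, THF, 0 °C) gives the terminal diene F9. Hydroboration of the monosubstituted vinyl end with 9-BBN (THF, 0 °C → rt) gives the B-alkyl-9-BBN F10, which is oxidised with NaOH/H2O2 to the homoallylic alcohol F11. Iodination (I2, PPh3, imidazole, CH2Cl2, 0 °C) then gives 10.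

**Further compounds**

F1 | step 7 | (1E,5E)-1-iodo-2,6,10-trimethylundeca-1,5,9-triene | I/C=C(\C)CC/C=C(\C)CCC=C(C)C
F2 | step 7 | [(3E,7E,11E)-3,7,11-trimethyl-13-(2,3,4,5-tetramethoxy-6-methylphenyl)trideca-3,7,11-trien-1-yl]lithium | COc1c(OC)c(C)c(C/C=C(\C)CC/C=C(\C)CC/C=C(\C)CC[Li])c(OC)c1OC
F3 | step 7 | bromo[(3E,7E,11E)-3,7,11-trimethyl-13-(2,3,4,5-tetramethoxy-6-methylphenyl)trideca-3,7,11-trien-1-yl]zinc | COc1c(OC)c(C)c(C/C=C(\C)CC/C=C(\C)CC/C=C(\C)CC[Zn]Br)c(OC)c1OC
F4 | step 2 | (6E,10E)-3-bromo-2,6,10-trimethyl-12-(2,3,4,5-tetramethoxy-6-methylphenyl)dodeca-6,10-dien-2-ol, racemic | COc1c(OC)c(C)c(C/C=C(\C)CC/C=C(\C)CCC(Br)C(C)(C)O)c(OC)c1OC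
F5 | step 2 | 2,2-dimethyl-3-[(3E,7E)-3,7-dimethyl-9-(2,3,4,5-tetramethoxy-6-methylphenyl)nona-3,7-dien-1-yl]oxirane, racemic | COc1c(OC)c(C)c(C/C=C(\C)CC/C=C(\C)CCC2OC2(C)C)c(OC)c1OC
F6 | step 2 | (4E,8E)-4,8-dimethyl-10-(2,3,4,5-tetramethoxy-6-methylphenyl)deca-4,8-dienal | COc1c(OC)c(C)c(C/C=C(\C)CC/C=C(\C)CCC=O)c(OC)c1OC
F7 | step 2 | ethyl (2E,6E,10E)-2,6,10-trimethyl-12-(2,3,4,5-tetramethoxy-6-methylphenyl)dodeca-2,6,10-trienoate | COc1c(OC)c(C)c(C/C=C(\C)CC/C=C(\C)CC/C=C(\C)C(=O)OCC)c(OC)c1OC
F8 | step 4 | (2E,6E,10E)-2,6,10-trimethyl-12-(2,3,4,5-tetramethoxy-6-methylphenyl)dodeca-2,6,10-trienal | COc1c(OC)c(C)c(C/C=C(\C)CC/C=C(\C)CC/C=C(\C)C=O)c(OC)c1OC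
F9 | step 4 | 1,2,3,4-tetramethoxy-5-methyl-6-[(2E,6E,10E)-3,7,11-trimethyltrideca-2,6,10,12-tetraen-1-yl]benzene | COc1c(OC)c(C)c(C/C=C(\C)CC/C=C(\C)CC/C=C(\C)C=C)c(OC)c1OC
F10 | step 4 | 9-[(3E,7E,11E)-3,7,11-trimethyl-13-(2,3,4,5-tetramethoxy-6-methylphenyl)trideca-3,7,11-trien-1-yl]-9-borabicyclo[3.3.1]nonane (bridgeheads necessarily cis) | COc1c(OC)c(C)c(C/C=C(\C)CC/C=C(\C)CC/C=C(\C)CCB2C3CCCC2CCC3)c(OC)c1OC
F11 | step 4 | (3E,7E,11E)-3,7,11-trimethyl-13-(2,3,4,5-tetramethoxy-6-methylphenyl)trideca-3,7,11-trien-1-ol | COc1c(OC)c(C)c(C/C=C(\C)CC/C=C(\C)CC/C=C(\C)CCO)c(OC)c1OC
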